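A direct plan would alkylate the ring-A phenol with a bromoacetate, attach the aryloxyacetic acid to a benzyl oxazolidinone auxiliary (imide A1) and run a boron syn-aldol with the ring-B aldehyde (aldol A2). (Ring A = 4-allyl-2,6-dimethoxyphenyl, ring B = 3,4,5-trimethoxyphenyl, C7 = carbonyl carbon, C8 = stereocentre, C9 = methyl.)
It would then silylate, reduce off the auxiliary, tosylate, displace with hydride, desilylate (alcohol A3) and oxidise to the ketone.
Its weakest steps would be:
(a) the aldol, which sets a C7 carbinol centre only to erase it and brings C9 in as an acyl carbon at the wrong oxidation level;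
(b) the five operations from silylation to desilylation, which only turn that acyl carbon into CH3 and include a hydride displacement on late material beside a carbon bearing an aryloxy leaving group;
(c) the closing oxidation of A3, which unveils the enolisable α-aryloxy aryl ketone in the last step, where C8 can only lose enantiopurity.

**Plan of the new route**
The retrosynthesis cuts the C8–O(ring A) bond together with C8–H last, as an O–H insertion of a C8 carbene into 4-allyl-2,6-dimethoxyphenol used as bought.
It then cuts C8=N2 (diazo transfer onto the propiophenone) and finally the C7–CH2 bond, back to the ring-B acid chloride and an ethyl Grignard reagent.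
The enabling feature is that C8 is both the α-carbon of the C7 aryl ketone on ring B and the carbon bound to the phenolic oxygen of ring A, so C8 can be a diazo (carbene) carbon.
No ring is formed: both benzene rings are purchased, ring B enters in the first step and ring A in the last.
C9 arrives as CH3 and C7 as C=O in the first step, so no carbinol centre is made and erased, no deoxygenation run or hydride displacement is needed, and no oxidation is run beside C8; the stereocentre is created last, under non-basic conditions.

Key step: step 3

Remark: which antipode of the chiral acid in step 3 gives the (R)-ketone cannot be fixed from precedent alone. The route is written for the antipode that gives R, to be confirmed in a first run against a sample from the fallback to step 3. Catalyst-bound species of step 3 (rhodium carbene, rhodium-associated oxonium ylide) are not numbered.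

Step 1
Reactants: 1 3,4,5-trimethoxybenzoyl chloride; 2 ethylmagnesium bromide
Product: 3 1-(3,4,5-trimethoxyphenyl)propan-1-one
Conditions: Fe(acac)3 (3 mol%), THF, −78 °C; aq. NH4Cl
Reagents that add atoms: none
Why: Iron-catalysed acylation of a Grignard reagent (Kumada-type cross-coupling with an acid chloride), in which the catalysed C–C coupling at −78 °C outruns addition of EtMgBr to the product ketone, so C7 (C=O) and C9 (CH3) are in place at their final oxidation levels.

Step 2
Reactants: 3 1-(3,4,5-trimethoxyphenyl)propan-1-one
Product: 5 2-diazo-1-(3,4,5-trimethoxyphenyl)propan-1-one, via trifluoroacetyl diketone 4 (not isolated)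
Conditions: LiN(SiMe3)2, THF, −78 °C; CF3CO2CH2CF3; aq. HCl work-up, crude 4 used directly; 4-acetamidobenzenesulfonyl azide, Et3N, MeCN, rt
Reagents that add atoms: 4-acetamidobenzenesulfonyl azide, CC(=O)Nc1ccc(cc1)S(=O)(=O)N=[N+]=[N-]; 2,2,2-trifluoroethyl trifluoroacetate, O=C(OCC(F)(F)F)C(F)(F)F (its atoms stay only in 4)
Why: Deacylative (detrifluoroacetylative) Regitz diazo transfer, in which Claisen trifluoroacetylation makes C8 acidic enough for triethylamine, the enolate attacks the terminal azide nitrogen and the triazoline fragments with loss of the trifluoroacetyl group as the N-acyl sulfonamide to leave C8=N2; no stereocentre is involved.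

Step 3
Reactants: 5 2-diazo-1-(3,4,5-trimethoxyphenyl)propan-1-one; 6 4-allyl-2,6-dimethoxyphenol (1.2 equiv)
Product: 8 (R)-2-(4-allyl-2,6-dimethoxyphenoxy)-1-(3,4,5-trimethoxyphenyl)propan-1-one, via Z-enol 7 (not isolated)
Conditions: Rh2(O2CCPh3)4 (1 mol%), (R)-6,6'-di(2-naphthyl)-1,1'-spirobiindane-7,7'-diyl hydrogen phosphate (5 mol%; antipode if required, see remark), 5 Å MS, CHCl3, −20 → 0 °C, slow addition of 5
Reagents that add atoms: none
Why: Proposed new method: enantioselective carbene insertion into a phenolic O–H bond is the closest known reaction type (copper/spiro-bisoxazoline catalysis with α-diazopropionates, which gives the same ArO–CH(CH3)–C(=O) motif, and dirhodium carboxylate/chiral spiro phosphoric acid catalysis with α-diazo ketones and alcohols or amines), but an α-alkyl α-diazo aryl ketone has not been combined with a di-ortho-substituted phenol, so the step is argued from the mechanism. The divalent rhodium carboxylate expels N2 from 5 to give an electrophilic rhodium carbene at C8, the phenolic oxygen of 6 adds to it, and the rhodium-associated oxonium ylide collapses by O-to-O proton shift to the metal-free Z-enol 7. The chiral phosphoric acid then acts as a bifunctional proton shuttle (P=O accepts the enol O–H while P–OH delivers H to C8) in a hydrogen-bonded transition state whose 6,6'-aryl walls differentiate the two faces of C8, so the acid alone sets C8 as R; no ring is closed. The step needs O–H insertion to win over cyclopropanation of the allyl C=C, aromatic C–H functionalisation and 1,2-hydride shift from C9. This is secured because the free OH is the most nucleophilic site of 6, both ortho positions and the para position of ring A are substituted, the allyl group is an unactivated monosubstituted alkene, the C9 hydrogens are primary, and bulky triphenylacetate ligands at low temperature disfavour hydride migration. The ketone appears at its final oxidation level under non-basic conditions, so the labile C8–H of 8 meets no enolising reagent, and slow addition of 5 keeps azine and carbonyl-ylide formation low.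

**Compound list**
1 | 3,4,5-trimethoxybenzoyl chloride | COc1cc(cc(OC)c1OC)C(=O)Cl | starting material
2 | ethylmagnesium bromide | CC[Mg]Br | starting material
3 | 1-(3,4,5-trimethoxyphenyl)propan-1-one | CCC(=O)c1cc(OC)c(OC)c(OC)c1 | intermediate
4 | 4,4,4-trifluoro-2-methyl-1-(3,4,5-trimethoxyphenyl)butane-1,3-dione (racemic, configuration at C2 irrelevant) | COc1cc(cc(OC)c1OC)C(=O)C(C)C(=O)C(F)(F)F | intermediate
5 | 2-diazo-1-(3,4,5-trimethoxyphenyl)propan-1-one | CC(=[N+]=[N-])C(=O)c1cc(OC)c(OC)c(OC)c1 | intermediate
6 | 4-allyl-2,6-dimethoxyphenol | C=CCc1cc(OC)c(O)c(OC)c1 | starting material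
7 | (Z)-2-(4-allyl-2,6-dimethoxyphenoxy)-1-(3,4,5-trimethoxyphenyl)prop-1-en-1-ol | C=CCc1cc(OC)c(O/C(C)=C(\O)c2cc(OC)c(OC)c(OC)c2)c(OC)c1 | intermediate
8 | (R)-2-(4-allyl-2,6-dimethoxyphenoxy)-1-(3,4,5-trimethoxyphenyl)propan-1-one | C=CCc1cc(OC)c(O[C@H](C)C(=O)c2cc(OC)c(OC)c(OC)c2)c(OC)c1 | target

Total step count: 3. Longest linear sequence: 3 steps (1 → 3 → 5 → 8); the phenol 6 is used as purchased.

**Steps most likely to fail**

Step 3 (proposed new method). Enantiocontrol may be lost through tautomerisation of the enol by achiral proton shuttles (phenol, adventitious water). The carbene may also be diverted into 1,2-hydride shift or alkene cyclopropanation. The fallback sets out from 6, returns at 8 and uses only known chemistry. Compound 6 would be etherified with ethyl (S)-lactate under Mitsunobu conditions (PPh3, diisopropyl azodicarboxylate, THF, 0 °C → rt); the SN2 step inverts the lactate centre and should give ethyl (R)-2-(4-allyl-2,6-dimethoxyphenoxy)propanoate F1. MeNHOMe·HCl/iPrMgCl (THF, −20 °C) should convert F1 into the Weinreb amide (R)-2-(4-allyl-2,6-dimethoxyphenoxy)-N-methoxy-N-methylpropanamide F2. 3,4,5-Trimethoxyphenylmagnesium bromide F3 (from 5-bromo-1,2,3-trimethoxybenzene and Mg, THF) would be added to F2 at −20 → 0 °C. The stable magnesium chelate should release 8 only on cold aqueous NH4Cl quench, so C8 is not enolised.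

Step 2. C-Trifluoroacetylation of the enolate may be incomplete, or the diketone may undergo retro-Claisen cleavage before diazo transfer and return the ketone. The fallback sets out from 3 and returns at 5. Riley oxidation of 3 (SeO2, dioxane/H2O, reflux) should give 1-(3,4,5-trimethoxyphenyl)propane-1,2-dione F4. Condensation with 4-methylbenzenesulfonohydrazide (MeOH, rt) at the unconjugated C8 carbonyl should give 2-(4-methylbenzenesulfonylhydrazono)-1-(3,4,5-trimethoxyphenyl)propan-1-one F5 (C=N geometry immaterial). Bamford–Stevens-type elimination of sulfinate (Et3N or aq. NaOH, CH2Cl2, 0 °C → rt) should then give 5.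

Step 1. The Grignard reagent may over-add to the ketone, or the acid chloride may be reduced under iron catalysis. The fallback sets out from 1 and returns at 3. Compound 1 would be converted with MeNHOMe·HCl and pyridine (CH2Cl2, 0 °C) into N-methoxy-3,4,5-trimethoxy-N-methylbenzamide F6. Its stable chelate with EtMgBr (2, THF, 0 °C) should give 3 on aqueous quench without over-addition (Weinreb ketone synthesis).

**Further compounds**
F1 | step 3 | ethyl (R)-2-(4-allyl-2,6-dimethoxyphenoxy)propanoate | C=CCc1cc(OC)c(O[C@H](C)C(=O)OCC)c(OC)c1
F2 | step 3 | (R)-2-(4-allyl-2,6-dimethoxyphenoxy)-N-methoxy-N-methylpropanamide | C=CCc1cc(OC)c(O[C@H](C)C(=O)N(C)OC)c(OC)c1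
F3 | step 3 | 3,4,5-trimethoxyphenylmagnesium bromide | COc1cc([Mg]Br)cc(OC)c1OC
F4 | step 2 | 1-(3,4,5-trimethoxyphenyl)propane-1,2-dione | CC(=O)C(=O)c1cc(OC)c(OC)c(OC)c1
F5 | step 2 | 2-(4-methylbenzenesulfonylhydrazono)-1-(3,4,5-trimethoxyphenyl)propan-1-one | CC(=NNS(=O)(=O)c1ccc(C)cc1)C(=O)c2cc(OC)c(OC)c(OC)c2
F6 | step 1 | N-methoxy-3,4,5-trimethoxy-N-methylbenzamide | COc1cc(cc(OC)c1OC)C(=O)N(C)OC
A1 | direct plan | (S)-4-benzyl-3-[2-(4-allyl-2,6-dimethoxyphenoxy)acetyl]oxazolidin-2-one | C=CCc1cc(OC)c(OCC(=O)N2[C@@H](Cc3ccccc3)COC2=O)c(OC)c1
A2 | direct plan | (S)-4-benzyl-3-[(2S,3R)-2-(4-allyl-2,6-dimethoxyphenoxy)-3-hydroxy-3-(3,4,5-trimethoxyphenyl)propanoyl]oxazolidin-2-one | C=CCc1cc(OC)c(O[C@H](C(=O)N2[C@@H](Cc3ccccc3)COC2=O)[C@H](O)c2cc(OC)c(OC)c(OC)c2)c(OC)c1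
A3 | direct plan | (1R,2R)-2-(4-allyl-2,6-dimethoxyphenoxy)-1-(3,4,5-trimethoxyphenyl)propan-1-ol | C=CCc1cc(OC)c(O[C@H](C)[C@H](O)c2cc(OC)c(OC)c(OC)c2)c(OC)c1
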